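**Plan**
1. Retrosynthesis: the C2' ketone is taken back to an alcohol and the isovalerate is removed. The C1'–C2' bond is then cut to an 8-formylcoumarin and a 3-alkoxy-2-methylallyl unit. The formyl carbon goes back to bromine at C8 and the 6-methoxy to a phenol.
2. The coumarin is then cut through both rings at once, at C8a–C4a and C6–C5, to a 3-bromo-4-methoxyfuran that carries a (Z)-pent-2-en-4-ynoyl group on its 2-oxygen.
3. Enabling feature: the benzene ring has oxygen at C8a (lactone O1) and at C6, para to each other, with the C7 methoxy and the C8 branch between them. A 2-acyloxy-4-methoxyfuran leaves exactly this pattern when its ring oxygen becomes a C6–C8a bridge and the bridge opens.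
4. Forward: bromotetronate and enynoic acid give the furyl ester. One thermal step closes the pyranone and the benzene ring together. The C8 chain is then added by methylation, formylation, allylboration, acylation, acetal removal and oxidation.
5. Stereochemistry: the single stereocentre (C1', R) is set by the isopinocampheyl groups in an asymmetric γ-alkoxyallylboration of the C8 aldehyde. The second centre formed there (C2') is erased by the last oxidation.

Key step: step 5

Remark on the chemistry: the side chain is numbered C1' (benzylic) to C4' and the target SMILES is read as 1'R. It is assumed that the 2-methyl congener of the known (Z)-γ-(methoxymethoxy)allyl diisopinocampheylborane forms and reacts like the parent reagent.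

**Route**

Step 1
Reactants: 1 methyl tetronate (4-methoxyfuran-2(5H)-one)
Product: 2 3-bromo-4-methoxyfuran-2(5H)-one
Conditions: NBS, MeCN, rt, dark
Reagents that add atoms: N-bromosuccinimide, O=C1CCC(=O)N1Br
Why: C3 is the nucleophilic carbon of the enol ether (the α-carbon of the vinylogous carbonate), so electrophilic vinylic bromination with NBS followed by loss of the C3 proton should give the 3-bromotetronate.

Step 2
Reactants: 3 ethyl (Z)-3-iodoacrylate; 4 trimethylsilylacetylene
Product: 5 ethyl (2Z)-5-(trimethylsilyl)pent-2-en-4-ynoate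
Conditions: PdCl2(PPh3)2 (2 mol%), CuI (4 mol%), Et3N, THF, 0 °C to rt
Reagents that add atoms: none
Why: Sonogashira coupling, in which oxidative addition of the Z-vinyl iodide to zerovalent palladium (formed in the flask) proceeds with retention of geometry, the copper acetylide transmetalates and reductive elimination gives the Z-enyne, the silyl cap preventing double coupling.

Step 3
Reactants: 5 ethyl (2Z)-5-(trimethylsilyl)pent-2-en-4-ynoate
Product: 6 (2Z)-pent-2-en-4-ynoic acid
Conditions: LiOH, THF/H2O, 0 °C to rt; then 1 M HCl to pH 2 at 0 °C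
Reagents that add atoms: lithium hydroxide, [Li+].[OH-]
Why: Saponification of the ethyl ester, with hydroxide also attacking silicon to cleave the alkynyl C–Si bond (protodesilylation), while the carboxylate formed resists conjugate addition so the Z geometry should be kept.

Step 4
Reactants: 2 3-bromo-4-methoxyfuran-2(5H)-one; 6 (2Z)-pent-2-en-4-ynoic acid
Product: 9 3-bromo-4-methoxyfuran-2-yl (2Z)-pent-2-en-4-ynoate, via acid chloride 7 (not isolated), via potassium furanolate 8 (not isolated)
Conditions: 6, 1-chloro-N,N,2-trimethylprop-1-en-1-amine, CH2Cl2, 0 °C to rt; separately 2, KN(SiMe3)2, THF, −78 °C; acid chloride solution added at −78 °C; pH 7 buffer, rapid filtration through neutral alumina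
Reagents that add atoms: none
Why: The chloroenamine makes the acid chloride without HCl (no isomerisation or addition to the enyne), deprotonation of 2 at C5 gives an aromatic 2-furanolate, and this hard oxygen nucleophile with a potassium counter-ion should be acylated on oxygen (enolate O-acylation, as in the known preparation of 2-furyl esters from butenolides) because only O-acylation keeps the furan aromatic.

Step 5
Reactants: 9 3-bromo-4-methoxyfuran-2-yl (2Z)-pent-2-en-4-ynoate
Product: 11 8-bromo-6-hydroxy-7-methoxy-2H-chromen-2-one, via oxa-bridged cycloadduct 10 (not isolated)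
Conditions: 1,2-dichlorobenzene (0.01 M), BHT (10 mol%), Ar, 150 °C
Reagents that add atoms: none
Why: Proposed new method: heating should drive a normal-demand intramolecular [4+2] cycloaddition in which the electron-rich furan (diene C2 to C5, raised by the 4-methoxy and 2-acyloxy groups) adds across the terminal alkyne, whose LUMO is lowered through the Z-enoate; the inner alkyne carbon bonds to furan C2 (the C8a–C4a bond) and the terminal carbon to furan C5 (the C6–C5 bond), giving 7-oxanorbornadiene 10. The closest known reaction type is the intramolecular Diels–Alder reaction of 2-amino-, 2-alkoxy- or 2-silyloxyfurans with tethered alkynes followed by oxa-bridge opening to anilines or phenols; what is new is that an ester through the furan 2-oxygen is the tether and stays in the product as the lactone. The pyranone closes as a six-membered ring through the four-atom O–C(=O)–CH=CH tether (the Z-alkene and the s-cis ester conformer hold the alkyne over the furan), and the carbocycle closes in the same event as the six-membered ring of the cycloadduct. The bridge should then ionise at C8a, where the cation is stabilised by the lactone oxygen and, through the C7=C8 double bond, by the C7 methoxy group, so the bridge oxygen stays on C6 and loss of the C6 proton gives the phenol; no stereocentre remains. The step needs only regiocontrol and suppression of bimolecular reaction: the tether allows a single alignment of alkyne and furan, the Z geometry from step 2 gives the reach, high dilution disfavours intermolecular cycloaddition, and the 3-bromo substituent is expected to help as halogens do in related furan cycloadditions.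

Step 6
Reactants: 11 8-bromo-6-hydroxy-7-methoxy-2H-chromen-2-one
Product: 12 8-bromo-6,7-dimethoxy-2H-chromen-2-one
Conditions: MeI, K2CO3, acetone, 50 °C
Reagents that add atoms: iodomethane, CI
Why: Williamson ether synthesis, the C6 phenoxide formed with K2CO3 being methylated by MeI while anhydrous carbonate leaves the lactone and the aryl bromide untouched.

Step 7
Reactants: 12 8-bromo-6,7-dimethoxy-2H-chromen-2-one
Product: 13 6,7-dimethoxy-2-oxo-2H-chromene-8-carbaldehyde
Conditions: Pd(OAc)2 (1 mol%), di(1-adamantyl)-n-butylphosphine (3 mol%), TMEDA, CO/H2 (1:1, 5 bar), toluene, 100 °C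
Reagents that add atoms: carbon monoxide, [C-]#[O+]
Why: Palladium-catalysed reductive carbonylation (formylation) of an aryl bromide, in which oxidative addition, CO insertion and hydrogenolysis of the acyl–palladium bond give the aldehyde; the bulky electron-rich phosphine is suited to a doubly ortho-substituted, electron-rich bromide, and the CO atmosphere should suppress hydrogenation of the C3=C4 bond.

Step 8
Reactants: 14 2-methylprop-2-en-1-ol
Product: 15 3-(methoxymethoxy)-2-methylprop-1-ene
Conditions: MOMCl, i-Pr2NEt, CH2Cl2, 0 °C to rt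
Reagents that add atoms: chloromethyl methyl ether, COCCl
Why: Standard alkoxymethylation of a primary alcohol by the highly electrophilic α-chloro ether under amine base.

Step 9
Reactants: 13 6,7-dimethoxy-2-oxo-2H-chromene-8-carbaldehyde; 15 3-(methoxymethoxy)-2-methylprop-1-ene
Product: 18 8-[(1R,2R)-1-hydroxy-2-(methoxymethoxy)-3-methylbut-3-en-1-yl]-6,7-dimethoxy-2H-chromen-2-one, via allylborane 16 (not isolated), via borinate ester 17 (not isolated)
Conditions: 15, s-BuLi, THF, −78 °C; (−)-Ipc2BOMe [from (+)-α-pinene], −78 °C; BF3·OEt2, −78 °C; then 13 in THF/CH2Cl2, −78 °C; pH 7 phosphate buffer, MeOH, 30% H2O2, 0 °C to rt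
Reagents that add atoms: none
Why: Asymmetric γ-alkoxyallylboration (Brown type), in which oxygen-directed α-lithiation gives the chelated Z-alkoxyallyl anion, boron takes the unsubstituted terminus, and the allylborane adds through a closed chair (Zimmerman–Traxler) transition state with the aryl group equatorial; the isopinocampheyl groups derived from (+)-α-pinene are expected to direct attack to the Si face of the aldehyde, which sets C1' as R, the Z geometry gives the syn (2'R) ether that is erased later, and the lactone is inert to the allylborane.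

Step 10
Reactants: 18 8-[(1R,2R)-1-hydroxy-2-(methoxymethoxy)-3-methylbut-3-en-1-yl]-6,7-dimethoxy-2H-chromen-2-one
Product: 19 (1R,2R)-1-(6,7-dimethoxy-2-oxo-2H-chromen-8-yl)-2-(methoxymethoxy)-3-methylbut-3-en-1-yl 3-methylbutanoate
Conditions: isovaleryl chloride, pyridine, DMAP (cat.), CH2Cl2, 0 °C to rt
Reagents that add atoms: 3-methylbutanoyl chloride, CC(C)CC(=O)Cl
Why: DMAP-catalysed acylation of the secondary benzylic alcohol through the acylpyridinium ion, with no bond to C1' broken so that its configuration is retained.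

Step 11
Reactants: 19 (1R,2R)-1-(6,7-dimethoxy-2-oxo-2H-chromen-8-yl)-2-(methoxymethoxy)-3-methylbut-3-en-1-yl 3-methylbutanoate
Product: 20 (1R,2R)-1-(6,7-dimethoxy-2-oxo-2H-chromen-8-yl)-2-hydroxy-3-methylbut-3-en-1-yl 3-methylbutanoate
Conditions: Me2BBr, CH2Cl2, −78 °C; then NaHCO3 (aq)/THF, −78 to 0 °C
Reagents that add atoms: none
Why: Dimethylboron bromide cleaves acetal-type ethers at −78 °C by coordination to the acetal oxygen and bromide transfer, the bromomethyl ether hydrolysing on the bicarbonate quench; the ester, lactone, aryl methyl ethers and alkene should survive at this temperature, and the cold near-neutral work-up limits 1,2-acyl migration to the new hydroxyl.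

Step 12
Reactants: 20 (1R,2R)-1-(6,7-dimethoxy-2-oxo-2H-chromen-8-yl)-2-hydroxy-3-methylbut-3-en-1-yl 3-methylbutanoate
Product: 21 (1R)-1-(6,7-dimethoxy-2-oxo-2H-chromen-8-yl)-3-methyl-2-oxobut-3-en-1-yl 3-methylbutanoate (CNP0283239.1)
Conditions: Dess–Martin periodinane, NaHCO3, CH2Cl2, 0 °C to rt
Reagents that add atoms: none
Why: Dess–Martin oxidation (ligand exchange at iodine, then intramolecular removal of the carbinol hydrogen) works under buffered, non-basic conditions, so the allylic alcohol should become the isopropenyl ketone without enolising the now α-keto benzylic C1' centre and without conjugate addition to the enone.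

**Compound list**
1 | methyl tetronate (4-methoxyfuran-2(5H)-one) | COC1=CC(=O)OC1 | starting material
2 | 3-bromo-4-methoxyfuran-2(5H)-one | COC1=C(Br)C(=O)OC1 | intermediate
3 | ethyl (Z)-3-iodoacrylate | CCOC(=O)/C=C\I | starting material
4 | trimethylsilylacetylene | C#C[Si](C)(C)C | starting material
5 | ethyl (2Z)-5-(trimethylsilyl)pent-2-en-4-ynoate | CCOC(=O)/C=C\C#C[Si](C)(C)C | intermediate
6 | (2Z)-pent-2-en-4-ynoic acid | C#C/C=C\C(=O)O | intermediate
7 | (2Z)-pent-2-en-4-ynoyl chloride | C#C/C=C\C(=O)Cl | intermediate (not isolated)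
8 | potassium 3-bromo-4-methoxyfuran-2-olate | [K+].[O-]c1occ(OC)c1Br | intermediate (not isolated)
9 | 3-bromo-4-methoxyfuran-2-yl (2Z)-pent-2-en-4-ynoate | C#C/C=C\C(=O)Oc1occ(OC)c1Br | intermediate
10 | 8-bromo-6,8a-epoxy-7-methoxy-6,8a-dihydro-2H-chromen-2-one (oxygen bridge from C6 to C8a; racemic, one enantiomer drawn) | COC1=C(Br)[C@@]23OC(=O)C=CC2=C[C@@H]1O3 | intermediate (not isolated)
11 | 8-bromo-6-hydroxy-7-methoxy-2H-chromen-2-one | COc1c(O)cc2ccc(=O)oc2c1Br | intermediate
12 | 8-bromo-6,7-dimethoxy-2H-chromen-2-one | COc1cc2ccc(=O)oc2c(Br)c1OC | intermediate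
13 | 6,7-dimethoxy-2-oxo-2H-chromene-8-carbaldehyde | COc1cc2ccc(=O)oc2c(C=O)c1OC | intermediate
14 | 2-methylprop-2-en-1-ol | C=C(C)CO | starting material
15 | 3-(methoxymethoxy)-2-methylprop-1-ene | C=C(C)COCOC | intermediate
16 | [(2Z)-3-(methoxymethoxy)-2-methylprop-2-en-1-yl]diisopinocampheylborane (isopinocampheyl groups from (+)-α-pinene) | COCO/C=C(/C)CB([C@@H]1C[C@@H]2C[C@H]([C@H]1C)C2(C)C)[C@@H]1C[C@@H]2C[C@H]([C@H]1C)C2(C)C | intermediate (not isolated)
17 | (1R,2R)-1-(6,7-dimethoxy-2-oxo-2H-chromen-8-yl)-2-(methoxymethoxy)-3-methylbut-3-en-1-yl diisopinocampheylborinate | C=C(C)[C@@H](OCOC)[C@H](OB([C@@H]1C[C@@H]2C[C@H]([C@H]1C)C2(C)C)[C@@H]1C[C@@H]2C[C@H]([C@H]1C)C2(C)C)c1c(OC)c(OC)cc2ccc(=O)oc12 | intermediate (not isolated)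
18 | 8-[(1R,2R)-1-hydroxy-2-(methoxymethoxy)-3-methylbut-3-en-1-yl]-6,7-dimethoxy-2H-chromen-2-one | C=C(C)[C@@H](OCOC)[C@H](O)c1c(OC)c(OC)cc2ccc(=O)oc12 | intermediate
19 | (1R,2R)-1-(6,7-dimethoxy-2-oxo-2H-chromen-8-yl)-2-(methoxymethoxy)-3-methylbut-3-en-1-yl 3-methylbutanoate | C=C(C)[C@@H](OCOC)[C@H](OC(=O)CC(C)C)c1c(OC)c(OC)cc2ccc(=O)oc12 | intermediate
20 | (1R,2R)-1-(6,7-dimethoxy-2-oxo-2H-chromen-8-yl)-2-hydroxy-3-methylbut-3-en-1-yl 3-methylbutanoate | C=C(C)[C@@H](O)[C@H](OC(=O)CC(C)C)c1c(OC)c(OC)cc2ccc(=O)oc12 | intermediate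
21 | (1R)-1-(6,7-dimethoxy-2-oxo-2H-chromen-8-yl)-3-methyl-2-oxobut-3-en-1-yl 3-methylbutanoate | C=C(C)C(=O)[C@H](OC(=O)CC(C)C)c1c(OC)c(OC)cc2ccc(=O)oc12 | target

**Count**
Total steps: 12. Longest linear sequence: 10 steps (steps 2, 3, 4, 5, 6, 7, 9, 10, 11, 12).

**Steps most likely to fail**

Step 5 (proposed new method). The cycloaddition may not start, because the furyl ester has to reach its s-cis conformer. Thermal acyl migration, hydrolysis of the activated ester or Z-to-E isomerisation of the tether may be faster. The fallback uses known intermolecular chemistry and sets out from 2. Silylation (TBSOTf, Et3N, CH2Cl2, 0 °C) gives tert-butyl[(3-bromo-4-methoxyfuran-2-yl)oxy]dimethylsilane F1. Diels–Alder reaction with ethyl propiolate (toluene, 80 °C), with furan C5 bonding to the propiolate β-carbon as is usual for 2-silyloxyfurans, gives ethyl 6-bromo-1-[(tert-butyldimethylsilyl)oxy]-5-methoxy-7-oxabicyclo[2.2.1]hepta-2,5-diene-2-carboxylate F2 (not isolated). Its bridge opens in the flask, and desilylation with Et3N·3HF gives ethyl 3-bromo-2,5-dihydroxy-4-methoxybenzoate F3. Methylation of the non-chelated 5-hydroxyl (MeI, 1 equiv, K2CO3, acetone) gives ethyl 3-bromo-2-hydroxy-4,5-dimethoxybenzoate F4. Reduction with LiAlH4 gives 2-bromo-6-(hydroxymethyl)-3,4-dimethoxyphenol F5, and oxidation with MnO2 gives 3-bromo-2-hydroxy-4,5-dimethoxybenzaldehyde F6. Wittig reaction with ethyl (triphenylphosphoranylidene)acetate in refluxing N,N-diethylaniline gives ethyl (2Z)-3-(3-bromo-2-hydroxy-4,5-dimethoxyphenyl)prop-2-enoate F7 (not isolated; the E isomer equilibrates at this temperature), which lactonises. The route is rejoined at 12.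

Step 4. The ambident furanolate may be acylated at C5 instead of oxygen, and the activated furyl ester may hydrolyse during work-up. The fallback sets out from 2 and 6 and avoids both the metal enolate and the aqueous work-up. Compound 2 is silylated (Me3SiOTf, Et3N, CH2Cl2, 0 °C) to [(3-bromo-4-methoxyfuran-2-yl)oxy]trimethylsilane F8. Acid 6 is converted with cyanuric fluoride and pyridine into (2Z)-pent-2-en-4-ynoyl fluoride F9. The two are joined with catalytic tetrabutylammonium difluorotriphenylsilicate in THF at −40 °C: fluoride frees the furanolate only in the presence of the acyl fluoride and is regenerated as the silyl group leaves as its fluoride. Filtration and evaporation give 9, where the route is rejoined.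

Step 9. Lithiation of the 2-methylallyl ether may take place at the methyl group instead of the OCH2 group, and the more crowded β-methyl reagent may add to the doubly ortho-substituted aldehyde with lower facial selectivity. The fallback sets out from 13, uses the well-known parent reagent and builds the methyl-bearing alkene afterwards. 3-(Methoxymethoxy)prop-1-ene F10 (from allyl alcohol as in step 8) is lithiated with s-BuLi and treated with (−)-Ipc2BOMe and BF3·OEt2 to give [(2Z)-3-(methoxymethoxy)prop-2-en-1-yl]diisopinocampheylborane F11. Addition to 13 gives (1R,2R)-1-(6,7-dimethoxy-2-oxo-2H-chromen-8-yl)-2-(methoxymethoxy)but-3-en-1-yl diisopinocampheylborinate F12 (not isolated), and buffered H2O2 work-up gives 8-[(1R,2R)-1-hydroxy-2-(methoxymethoxy)but-3-en-1-yl]-6,7-dimethoxy-2H-chromen-2-one F13. Isovalerylation as in step 10 gives (1R,2R)-1-(6,7-dimethoxy-2-oxo-2H-chromen-8-yl)-2-(methoxymethoxy)but-3-en-1-yl 3-methylbutanoate F14. Tsuji–Wacker oxidation (PdCl2, CuCl, O2, DMF/H2O) gives (1R,2S)-1-(6,7-dimethoxy-2-oxo-2H-chromen-8-yl)-2-(methoxymethoxy)-3-oxobutyl 3-methylbutanoate F15. Non-basic methylenation with Zn, CH2Br2 and TiCl4 gives 19, where the route is rejoined.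

**Further compounds**
F1 | step 5 | tert-butyl[(3-bromo-4-methoxyfuran-2-yl)oxy]dimethylsilane | COc1coc(O[Si](C)(C)C(C)(C)C)c1Br
F2 | step 5 | ethyl 6-bromo-1-[(tert-butyldimethylsilyl)oxy]-5-methoxy-7-oxabicyclo[2.2.1]hepta-2,5-diene-2-carboxylate (racemic, one enantiomer drawn) | CCOC(=O)C1=C[C@@H]2O[C@@]1(O[Si](C)(C)C(C)(C)C)C(Br)=C2OC
F3 | step 5 | ethyl 3-bromo-2,5-dihydroxy-4-methoxybenzoate | CCOC(=O)c1cc(O)c(OC)c(Br)c1O
F4 | step 5 | ethyl 3-bromo-2-hydroxy-4,5-dimethoxybenzoate | CCOC(=O)c1cc(OC)c(OC)c(Br)c1O
F5 | step 5 | 2-bromo-6-(hydroxymethyl)-3,4-dimethoxyphenol | OCc1cc(OC)c(OC)c(Br)c1O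
F6 | step 5 | 3-bromo-2-hydroxy-4,5-dimethoxybenzaldehyde | O=Cc1cc(OC)c(OC)c(Br)c1O
F7 | step 5 | ethyl (2Z)-3-(3-bromo-2-hydroxy-4,5-dimethoxyphenyl)prop-2-enoate | CCOC(=O)/C=C\c1cc(OC)c(OC)c(Br)c1O
F8 | step 4 | [(3-bromo-4-methoxyfuran-2-yl)oxy]trimethylsilane | COc1coc(O[Si](C)(C)C)c1Br
F9 | step 4 | (2Z)-pent-2-en-4-ynoyl fluoride | C#C/C=C\C(F)=O
F10 | step 9 | 3-(methoxymethoxy)prop-1-ene | C=CCOCOC
F11 | step 9 | [(2Z)-3-(methoxymethoxy)prop-2-en-1-yl]diisopinocampheylborane | COCO/C=C\CB([C@@H]1C[C@@H]2C[C@H]([C@H]1C)C2(C)C)[C@@H]1C[C@@H]2C[C@H]([C@H]1C)C2(C)C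
F12 | step 9 | (1R,2R)-1-(6,7-dimethoxy-2-oxo-2H-chromen-8-yl)-2-(methoxymethoxy)but-3-en-1-yl diisopinocampheylborinate | C=C[C@@H](OCOC)[C@H](OB([C@@H]1C[C@@H]2C[C@H]([C@H]1C)C2(C)C)[C@@H]1C[C@@H]2C[C@H]([C@H]1C)C2(C)C)c1c(OC)c(OC)cc2ccc(=O)oc12
F13 | step 9 | 8-[(1R,2R)-1-hydroxy-2-(methoxymethoxy)but-3-en-1-yl]-6,7-dimethoxy-2H-chromen-2-one | C=C[C@@H](OCOC)[C@H](O)c1c(OC)c(OC)cc2ccc(=O)oc12
F14 | step 9 | (1R,2R)-1-(6,7-dimethoxy-2-oxo-2H-chromen-8-yl)-2-(methoxymethoxy)but-3-en-1-yl 3-methylbutanoate | C=C[C@@H](OCOC)[C@H](OC(=O)CC(C)C)c1c(OC)c(OC)cc2ccc(=O)oc12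
F15 | step 9 | (1R,2S)-1-(6,7-dimethoxy-2-oxo-2H-chromen-8-yl)-2-(methoxymethoxy)-3-oxobutyl 3-methylbutanoate | CC(=O)[C@@H](OCOC)[C@H](OC(=O)CC(C)C)c1c(OC)c(OC)cc2ccc(=O)oc12
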